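**Remark on numbering and one assumption.** The chain is numbered from the ether carbon: C1 (OCH2), C2 (CH–OOH), C3 (=CH2), C4 (CH2), C5 (C=O), C6=C7(CH3)2. The target is (2S). Assumption: both enantiomers of the glycerate ester 1 are commercial; the (S)-ester is used because step 7 inverts C2.

## The problem

- The target is an acyclic C10 chain bound through O–C1 to methyl vanillate. No ring has to be made; the difficulty lies in five adjacent functional carbons: C1H2–OAr, C2(H)–OOH, C3(=CH2), C4H2 and the C5 enone.
- C2 is the only stereocentre and nothing in the molecule can control it. C1 is a CH2 and the alkene terminus on C3 is a bare CH2, so no stereocentre can be placed from which chirality could be passed along C2–C3=CH2 by a 1,3-transposition or an ene-type process.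
- C2 must therefore be set either by an external chiral agent or by substitution at a C2–O centre that already has a defined configuration.
- The skipped array C3(=CH2)–C4H2–C5(=O) is thermodynamically fragile: base moves the alkene into conjugation, and a free C2–OH can close onto C5 and aromatise to a furan under acid.
- The secondary allylic hydroperoxide is reduced by phosphines, sulfides, hydrides and low-valent metals, and fragments under base (Kornblum–DeLaMare at C2–H) and acid (Hock). It must be introduced last, and hydroperoxide anion cannot be used because it would epoxidise the enone and deprotonate C4.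
- The feature that makes the key step possible: C2 is a secondary carbon flanked by C1, which carries the electron-withdrawing aryloxy oxygen, and by the vinylic C3, whose alkene partner is an unsubstituted CH2. Ionisation at C2 is disfavoured, so a (2R) C2–O bond should be exchangeable for C2–OOH by SN2 with inversion.
- The triad C1(O)–C2(O)–C3, with C3 carrying two further carbon bonds, is a glyceric ester in disguise, so the C2 configuration can be bought.

## Retrosynthesis

**12 ⇒ 10 (through 11): the C2–OO bond.** Only the bond between C2 and the peroxide oxygen is cut; the hydroperoxide is traced back to the (2R)-alcohol 10, activated as triflate 11 and displaced by hydrogen peroxide with inversion. The neighbouring cut, the ene retron that also moves the alkene to C2=C3, builds the same array but cannot fix C2. This cut lets the configuration be programmed and removes the one group that tolerates almost no reagent. The precursor 10 is a robust alcohol in which phosphine, Lewis-acid and fluoride chemistry is still allowed. The forward step must be a clean SN2 under neutral, non-reducing, cold conditions.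

**10 ⇒ 9 ⇒ 7 + 8: the C4–C5 bond.** The ketone is disconnected between C4 and C5 into the allylsilane 7 and the acid chloride 8; the C2 hydroxyl is carried as a TES ether (9). An SE2′ acylation puts the double bond where the C–Si carbon was, so the C3=CH2 position is dictated by mechanism. Enolate vinylation or aldol-dehydration routes would let the alkene slip into conjugation. The precursor 7 has neither ketone nor enone. The forward reaction must be a fast, cold Lewis-acid acylation that leaves the silyl ether, aryl ether and ester intact.

**7 ⇒ 6 ⇒ 4 + 5: the C1–OAr bond.** The aryl ether is cut at C1–O, giving diol 4 and methyl vanillate 5. The position of this cut in the sequence is forced from both sides: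
- the benzoate ester of 5 would not survive the organometallic step that makes the allylsilane, so it enters after that step;
- a free 1,2-diol cannot coexist with the C5 ketone (ketalisation), so it enters before the acylation.

The forward reaction must etherify the primary hydroxyl only and leave C2–O untouched.

**4 ⇒ 3 ⇒ 1: C3–C4 and C3=CH2 from one ester carbon.** Both carbon substituents of C3 are cut back to the carboxyl carbon of the protected glycerate 1. Double addition of a silylmethyl-metal reagent followed by Peterson elimination turns CO2Me into C(=CH2)CH2SiMe3 (3), which supplies the exo-methylene and the C4 nucleophile together. The precursor is a commercial, enantiopure C3 unit. The forward reaction must not epimerise the α-alkoxy centre.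

## Roads not taken

**Alternative 1:** the most obvious route.
- Cut: the C2–OO bond together with a shift of the alkene back to C2=C3 (ene retron), giving the (E)-5-oxogeranyl ether A1 from 5.
- Forward key step: dye-sensitised photooxygenation (Schenck ene). Singlet oxygen should attack the electron-rich C2=C3 bond (the C6=C7 enone is deactivated), abstract a hydrogen from the C3 methyl group and give the hydroperoxide A2.
- Why the chosen plan is better: A2 is necessarily racemic, since A1 has no stereocentre and, with C1 a CH2, no directing allylic group can be installed. The single enantiomer would have to come from a resolution that discards half the material, and the sense of an enzymatic kinetic resolution cannot be predicted with confidence for this substituent pattern. Abstraction of the more acidic C4–H (giving a conjugated dienone hydroperoxide) and the need for geometrically pure A1 are further selectivity problems. This route is about three steps shorter and is kept as the fallback for the key step.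

**Alternative 2:**
- Cut: the C2–C3 bond, giving the aryloxyacetaldehyde A3 and a 2-metallated allylsilane.
- Forward key step: catalytic asymmetric Nozaki–Hiyama–Kishi alkenylation of A3 with a 2-haloallylsilane, which would give 6 directly.
- Why the chosen plan is better: the step count to 6 is the same (alkylation of 5, acetal hydrolysis, coupling). The ee of C2 would then depend on ligand control over an α-aryloxy aldehyde that can chelate and that hydrates and oligomerises easily. The later SN2 step can only transmit ee, not raise it. The glycerate 1 delivers the same three carbons with C2 already enantiopure.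

**Alternative 3:**
- Cut: the C2–OO bond at an epoxide, giving the (R)-vinyl epoxide A4.
- Forward key step: acid- or molybdenum-catalysed opening of A4 by hydrogen peroxide at the allylic carbon with inversion, giving the hydroperoxy alcohol A5, followed by O-arylation of the primary hydroxyl.
- Why the chosen plan is better: the aryl ether cannot be made once the hydroperoxide is present. A Mitsunobu reaction needs a phosphine, which reduces O–O. Williamson or SNAr conditions need base, under which the more acidic hydroperoxide is alkylated or fragments. Protecting the hydroperoxide adds steps. The aryl ether must therefore be in place before the O–O bond, which is the chosen order.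

Key step: step 7

## Steps

Step 1
Reactants: 1 methyl (4S)-2,2-dimethyl-1,3-dioxolane-4-carboxylate
Product: 3 trimethyl{2-[(4R)-2,2-dimethyl-1,3-dioxolan-4-yl]prop-2-en-1-yl}silane, via bis(silylmethyl) carbinol 2 (not isolated)
Conditions: Me3SiCH2MgCl (3.5 equiv), CeCl3, THF, −78 °C to rt; then SiO2, CH2Cl2, rt
Reagents that add atoms: (trimethylsilyl)methylmagnesium chloride, C[Si](C)(C)C[Mg]Cl
Why: The non-basic organocerium reagent should add twice to the ester without enolising the α-alkoxy centre, and the β-hydroxysilane 2 should undergo acid-promoted Peterson elimination to the 2-substituted allylsilane (ester-to-allylsilane conversion). No bond to the stereocentre is touched; its descriptor changes from S to R only because the ester carbon has become a vinyl carbon of lower CIP rank than CH2O.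

Step 2
Reactants: 3 trimethyl{2-[(4R)-2,2-dimethyl-1,3-dioxolan-4-yl]prop-2-en-1-yl}silane
Product: 4 (2R)-3-[(trimethylsilyl)methyl]but-3-ene-1,2-diol
Conditions: PPTS (cat.), MeOH, 40 °C
Reagents that add atoms: none
Why: Acid-catalysed transketalisation should remove the isopropylidene group under conditions too weakly acidic to protodesilylate the allylsilane; the stereocentre is not involved.

Step 3
Reactants: 4 (2R)-3-[(trimethylsilyl)methyl]but-3-ene-1,2-diol; 5 methyl 4-hydroxy-3-methoxybenzoate (methyl vanillate)
Product: 6 methyl 4-{[(2R)-2-hydroxy-3-[(trimethylsilyl)methyl]but-3-en-1-yl]oxy}-3-methoxybenzoate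
Conditions: PPh3, DIAD, THF, 0 °C to rt
Reagents that add atoms: none
Why: Mitsunobu etherification: the acidic phenol should displace the oxyphosphonium group of the primary hydroxyl much faster than that of the hindered secondary one, so the ether forms at C1 and the C2–O bond with its configuration is kept.

Step 4
Reactants: 6 methyl 4-{[(2R)-2-hydroxy-3-[(trimethylsilyl)methyl]but-3-en-1-yl]oxy}-3-methoxybenzoate
Product: 7 methyl 3-methoxy-4-{[(2R)-2-[(triethylsilyl)oxy]-3-[(trimethylsilyl)methyl]but-3-en-1-yl]oxy}benzoate
Conditions: TESCl, imidazole, DMF, 0 °C to rt
Reagents that add atoms: chlorotriethylsilane, CC[Si](Cl)(CC)CC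
Why: Standard silylation of a secondary alcohol; the TES ether prevents O-acylation and HCl release in step 5 and can be removed later under buffered, nearly neutral conditions.

Step 5
Reactants: 7 methyl 3-methoxy-4-{[(2R)-2-[(triethylsilyl)oxy]-3-[(trimethylsilyl)methyl]but-3-en-1-yl]oxy}benzoate; 8 3-methylbut-2-enoyl chloride
Product: 9 methyl 3-methoxy-4-{[(2R)-7-methyl-3-methylidene-5-oxo-2-[(triethylsilyl)oxy]oct-6-en-1-yl]oxy}benzoate
Conditions: TiCl4, CH2Cl2, −78 °C; NaHCO3 quench at −78 °C
Reagents that add atoms: none
Why: Lewis-acid-mediated acylation of a 2-substituted allylsilane (Hosomi–Sakurai-type SE2′): the activated acyl chloride should attack the CH2 terminus and the β-silyl cation should lose silicon, so the new C3=CH2 bond forms where the C–Si carbon was. The skipped enone is thus fixed by mechanism and not by thermodynamics; C2 is not involved.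

Step 6
Reactants: 9 methyl 3-methoxy-4-{[(2R)-7-methyl-3-methylidene-5-oxo-2-[(triethylsilyl)oxy]oct-6-en-1-yl]oxy}benzoate
Product: 10 methyl 4-{[(2R)-2-hydroxy-7-methyl-3-methylidene-5-oxooct-6-en-1-yl]oxy}-3-methoxybenzoate
Conditions: HF·pyridine, pyridine, THF, 0 °C
Reagents that add atoms: none
Why: Buffered fluoride cleavage of the TES ether should free the secondary alcohol without acid strong enough to dehydrate the γ-hydroxy ketone or base strong enough to move the C3 alkene. The open-chain form of 10 should prevail because hemiketalisation would cost the enone conjugation.

Step 7
Reactants: 10 methyl 4-{[(2R)-2-hydroxy-7-methyl-3-methylidene-5-oxooct-6-en-1-yl]oxy}-3-methoxybenzoate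
Product: 12 methyl 4-{[(2S)-2-hydroperoxy-7-methyl-3-methylidene-5-oxooct-6-en-1-yl]oxy}-3-methoxybenzoate (CNP0338697.1), via (2R)-triflate 11 (not isolated)
Conditions: Tf2O, 2,6-di-tert-butyl-4-methylpyridine, CH2Cl2, −78 °C; then anhydrous H2O2 in Et2O (large excess), −78 to −40 °C
Reagents that add atoms: hydrogen peroxide, OO; trifluoromethanesulfonic anhydride (atoms in 11 only), O=S(=O)(OS(=O)(=O)C(F)(F)F)C(F)(F)F
Why: Proposed new method: O-triflation of 10 at −78 °C should give the secondary allylic triflate 11, which neutral hydrogen peroxide (an α-effect nucleophile) should displace in a bimolecular substitution with Walden inversion, loss of a proton then giving the hydroperoxide. The closest known reaction types are the perhydrolysis of secondary alkyl sulfonates and halides, which inverts, and the displacement of secondary allylic mesylates by superoxide, which also inverts; a stereospecific perhydrolysis of an allylic triflate carrying a γ-keto group has not been shown. No ring is closed. The only new stereocentre, C2, is controlled by the configuration of C2 in 10, which comes from the glycerate 1: (2R) C–O becomes (2S) C–OO. The step needs SN2 to win over ionisation (racemisation), over SN2′ attack at the exo-methylene carbon, over capture of the triflate by the C5 carbonyl oxygen (five-membered oxocarbenium, then furan) and over elimination. Ionisation is disfavoured because the allyl cation would carry the electron-withdrawing aryloxymethyl group at one end and a bare CH2 at the other, the conjugated carbonyl is a weak neighbouring group, and a hindered base, low temperature and a high H2O2 concentration favour the bimolecular path. Neutral H2O2 should neither epoxidise the enone nor deprotonate C4, as hydroperoxide anion would. The hydroperoxide is formed last and meets no reductant, base or Lewis acid afterwards.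

## Compound list

1 | methyl (4S)-2,2-dimethyl-1,3-dioxolane-4-carboxylate | COC(=O)[C@@H]1COC(C)(C)O1 | starting material
2 | 2-[(4S)-2,2-dimethyl-1,3-dioxolan-4-yl]-1,3-bis(trimethylsilyl)propan-2-ol | C[Si](C)(C)CC(O)(C[Si](C)(C)C)[C@@H]1COC(C)(C)O1 | intermediate (not isolated)
3 | trimethyl{2-[(4R)-2,2-dimethyl-1,3-dioxolan-4-yl]prop-2-en-1-yl}silane | C=C(C[Si](C)(C)C)[C@@H]1COC(C)(C)O1 | intermediate
4 | (2R)-3-[(trimethylsilyl)methyl]but-3-ene-1,2-diol | C=C(C[Si](C)(C)C)[C@@H](O)CO | intermediate
5 | methyl 4-hydroxy-3-methoxybenzoate (methyl vanillate) | COC(=O)c1ccc(O)c(OC)c1 | starting material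
6 | methyl 4-{[(2R)-2-hydroxy-3-[(trimethylsilyl)methyl]but-3-en-1-yl]oxy}-3-methoxybenzoate | C=C(C[Si](C)(C)C)[C@@H](O)COc1ccc(C(=O)OC)cc1OC | intermediate
7 | methyl 3-methoxy-4-{[(2R)-2-[(triethylsilyl)oxy]-3-[(trimethylsilyl)methyl]but-3-en-1-yl]oxy}benzoate | C=C(C[Si](C)(C)C)[C@@H](O[Si](CC)(CC)CC)COc1ccc(C(=O)OC)cc1OC | intermediate
8 | 3-methylbut-2-enoyl chloride | CC(C)=CC(=O)Cl | starting material
9 | methyl 3-methoxy-4-{[(2R)-7-methyl-3-methylidene-5-oxo-2-[(triethylsilyl)oxy]oct-6-en-1-yl]oxy}benzoate | C=C(CC(=O)C=C(C)C)[C@@H](O[Si](CC)(CC)CC)COc1ccc(C(=O)OC)cc1OC | intermediate
10 | methyl 4-{[(2R)-2-hydroxy-7-methyl-3-methylidene-5-oxooct-6-en-1-yl]oxy}-3-methoxybenzoate | C=C(CC(=O)C=C(C)C)[C@@H](O)COc1ccc(C(=O)OC)cc1OC | intermediate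
11 | methyl 3-methoxy-4-{[(2R)-7-methyl-3-methylidene-5-oxo-2-{[(trifluoromethyl)sulfonyl]oxy}oct-6-en-1-yl]oxy}benzoate | C=C(CC(=O)C=C(C)C)[C@@H](OS(=O)(=O)C(F)(F)F)COc1ccc(C(=O)OC)cc1OC | intermediate (not isolated)
12 | methyl 4-{[(2S)-2-hydroperoxy-7-methyl-3-methylidene-5-oxooct-6-en-1-yl]oxy}-3-methoxybenzoate | C=C(CC(=O)C=C(C)C)[C@@H](COc1ccc(C(=O)OC)cc1OC)OO | target

## Step count and least certain steps

Total number of steps: 7. Longest linear sequence: 7 steps (1 to 12); 5 and 8 enter in steps 3 and 5.

**Step 7 (key step, Proposed new method).**
- What may go wrong: loss of stereochemical fidelity through ionisation of the allylic triflate; attack of hydrogen peroxide at the exo-methylene carbon (SN2′), giving the primary allylic hydroperoxide; intramolecular capture of the triflate by the C5 carbonyl oxygen followed by aromatisation to a furan; acid-induced fragmentation of the product during work-up. All of these arise because the leaving group sits on an allylic carbon with a ketone oxygen five atoms away.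
- Fallback (known chemistry): the approach changes from substitution at a pre-set centre to ene construction of the racemate followed by resolution. It sets out from 5 (with 8) and returns at 12.
- 8 is added to isoprene (SnCl4, CH2Cl2, −78 °C, 1,4-chloroacylation) to give, after removal of the Z isomer, the allylic chloride (6E)-8-chloro-2,6-dimethylocta-2,6-dien-4-one F1.
- 5 is O-alkylated with F1 (K2CO3, acetone, rt) to the ether A1 of Alternative 1.
- Dye-sensitised photooxygenation (O2, tetraphenylporphyrin, visible light, CH2Cl2, 0 °C) should give racemic A2.
- The enantiomers of A2 are separated by preparative HPLC on a chiral stationary phase. 12 is identified by reducing a sample with PPh3: its alcohol must be the mirror image of 10 from the main route on a chiral column.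

**Step 5.**
- What may go wrong: Lewis-acid-induced loss of the TES group or attack on the aryl ether and ester; migration of the new C3=CH2 bond into conjugation with the ketone while acid is still present during the quench.
- Fallback, from 7 to 9: Hosomi–Sakurai addition of 7 to 3-methylbut-2-enal (BF3·OEt2, CH2Cl2, −78 °C) should give the allylic carbinol methyl 4-{[(2R)-5-hydroxy-7-methyl-3-methylidene-2-[(triethylsilyl)oxy]oct-6-en-1-yl]oxy}-3-methoxybenzoate F2 as a mixture of C5 epimers. Oxidation with MnO2 (CH2Cl2, rt) removes that centre and gives 9. A milder Lewis acid and a neutral oxidation replace the acyl chloride.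

**Step 3.**
- What may go wrong: insufficient discrimination between the two hydroxyls, or closure of the activated diol to an epoxide instead of ether formation, because the secondary hydroxyl is allylic and close by.
- Fallback, from 4 to 6: regioselective tosylation of the primary hydroxyl (TsCl, Bu2SnO cat., Et3N, CH2Cl2) gives (2R)-2-hydroxy-3-[(trimethylsilyl)methyl]but-3-en-1-yl 4-methylbenzenesulfonate F3. K2CO3 closes F3 to the epoxide trimethyl{2-[(2R)-oxiran-2-yl]prop-2-en-1-yl}silane F4. Opening of F4 by the phenoxide of 5 at the terminal carbon (K2CO3, DMF, 60 °C) gives 6. The C2–O bond is never broken.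

**Step 6.**
- What may go wrong: cyclodehydration of the freed γ-hydroxy ketone to a furan under residual acid, or migration of the C3 alkene under basic fluoride.
- Fallback, from 6 to 10, omitting steps 4 to 6: 6 is acylated directly with 8 using Me2AlCl (2.2 equiv, CH2Cl2, −78 °C). The reagent first converts the hydroxyl into its aluminium alkoxide with loss of methane, then promotes the SE2′ acylation. Neutral work-up with Rochelle salt releases 10 without any acidic or basic deprotection. No new isolable compound is formed.

## Further compounds

F1 | step 7 | (6E)-8-chloro-2,6-dimethylocta-2,6-dien-4-one | CC(C)=CC(=O)C/C(C)=C/CCl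
F2 | step 5 | methyl 4-{[(2R)-5-hydroxy-7-methyl-3-methylidene-2-[(triethylsilyl)oxy]oct-6-en-1-yl]oxy}-3-methoxybenzoate (C5 epimers) | C=C(CC(O)C=C(C)C)[C@@H](O[Si](CC)(CC)CC)COc1ccc(C(=O)OC)cc1OC
F3 | step 3 | (2R)-2-hydroxy-3-[(trimethylsilyl)methyl]but-3-en-1-yl 4-methylbenzenesulfonate | C=C(C[Si](C)(C)C)[C@@H](O)COS(=O)(=O)c1ccc(C)cc1
F4 | step 3 | trimethyl{2-[(2R)-oxiran-2-yl]prop-2-en-1-yl}silane | C=C(C[Si](C)(C)C)[C@@H]1CO1
F0 | step 6 | none | none
A1 | alternative 1 | methyl 4-{[(2E)-3,7-dimethyl-5-oxoocta-2,6-dien-1-yl]oxy}-3-methoxybenzoate | COC(=O)c1ccc(OC/C=C(\C)CC(=O)C=C(C)C)c(OC)c1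
A2 | alternative 1 | racemic methyl 4-[(2-hydroperoxy-7-methyl-3-methylidene-5-oxooct-6-en-1-yl)oxy]-3-methoxybenzoate | C=C(CC(=O)C=C(C)C)C(COc1ccc(C(=O)OC)cc1OC)OO
A3 | alternative 2 | methyl 3-methoxy-4-(2-oxoethoxy)benzoate | COC(=O)c1ccc(OCC=O)c(OC)c1
A4 | alternative 3 | 2-methyl-6-[(2R)-oxiran-2-yl]hepta-2,6-dien-4-one | C=C(CC(=O)C=C(C)C)[C@@H]1CO1
A5 | alternative 3 | (7S)-7-hydroperoxy-8-hydroxy-2-methyl-6-methylideneoct-2-en-4-one | C=C(CC(=O)C=C(C)C)[C@H](OO)CO
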